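**Retrosynthetic overview**
- Locants follow the asbestinin skeleton: THF = O/C2/C1/C10/C9, cyclohexane = C1/C10/C11/C12/C13/C14, oxepane = C1/C2/C3/O/C16/C15/C14, oxonane = C2–C9 plus the THF oxygen; methyls C17 (on C15), C18 (on C3), C19 (on C7), C20 (on C12).
- Enabling feature: the oxepane shares its C1–C2 edge with the THF, whose ring oxygen sits on C2, so a C1=C2 dihydrofuran is nucleophilic at C1 and then electrophilic at C2. C3 carries an ether oxygen and C4 (an ester carbonyl in the precursor, so C3 is a ketene-acetal carbon), and C14 is allylic to the future C17 methyl (an allyl-cation terminus).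
- Key disconnection: the C1–C14 and C2–C3 bonds are cut together, leading from a cage lactone back to a 13-membered macrolactone. Forward, one cationic (5+2) cascade closes cyclohexane, oxepane and a temporary C3–C4(=O)–O–C8 lactone bridge that steers C3 to the C8 face of C2 (C1, C2, C3, C14 set).
- Before it: the macrolactone comes from Nozaki–Hiyama–Kishi closure at C14–C15 of an ester made from a lactate ether acid and a THF alcohol; the alcohol comes from (R)-γ-hydroxymethyl-butyrolactone by butenolide conjugate addition (C10) and crotylboration (C11, C12). After it: the lactone is opened, C15 reduced, C4 extended to C6 and C8 turned into the C7 vinyl iodide.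
- Ring order: THF (from the starting lactone) → macrolactone (step 14) → cyclohexane + oxepane + lactone bridge (step 17) → oxonane by Nozaki–Hiyama–Kishi closure at C6–C7 (step 26).

Key step: step 17

**Step 1**
Reactants: 1 (R)-5-(hydroxymethyl)dihydrofuran-2(3H)-one
Product: 2 (R)-5-[(tert-butyldimethylsilyloxy)methyl]dihydrofuran-2(3H)-one
Conditions: TBSCl, imidazole, DMF, 0 °C → rt
Reagents that add atoms: tert-butyldimethylsilyl chloride, CC(C)(C)[Si](C)(C)Cl
Why: Imidazole-promoted silyl ether formation masks the primary alcohol for the enolate and cuprate chemistry that follows; no stereocentre is touched.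

**Step 2**
Reactants: 2 (R)-5-[(tert-butyldimethylsilyloxy)methyl]dihydrofuran-2(3H)-one
Product: 4 (R)-5-[(tert-butyldimethylsilyloxy)methyl]furan-2(5H)-one, via selenide 3 (not isolated)
Conditions: LDA, THF, −78 °C; PhSeBr; then H2O2, pyridine, CH2Cl2, 0 °C → rt
Reagents that add atoms: none
Why: α-Selenenylation of the lactone enolate followed by selenoxide syn-elimination should give the endocyclic butenolide, C9 being untouched because the elimination runs under non-basic oxidative conditions.

**Step 3**
Reactants: 4 (R)-5-[(tert-butyldimethylsilyloxy)methyl]furan-2(5H)-one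
Product: 5 (4S,5R)-5-[(tert-butyldimethylsilyloxy)methyl]-4-vinyldihydrofuran-2(3H)-one
Conditions: CH2=CHMgBr, CuBr·SMe2 (cat.), THF, −78 → −40 °C; aq. NH4Cl
Reagents that add atoms: vinylmagnesium bromide, C=C[Mg]Br
Why: Copper-catalysed conjugate addition to a γ-substituted butenolide: the vinyl group should enter anti to the silyloxymethyl group on C9, which sets C10 (trans lactone).

**Step 4**
Reactants: 5 (4S,5R)-5-[(tert-butyldimethylsilyloxy)methyl]-4-vinyldihydrofuran-2(3H)-one
Product: 7 methyl acetal (2-methoxy-THF; C9 CH2OTBS trans to C10 vinyl; both anomers), via lactol 6 (not isolated)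
Conditions: DIBAL-H, CH2Cl2, −78 °C; then MeOH, PPTS (cat.), 0 °C
Reagents that add atoms: methanol, CO
Why: Partial lactone reduction and acid-catalysed acetalisation of the lactol should store C2 at the aldehyde level in a base- and oxidant-stable form; the anomer mixture is of no consequence because C2 becomes sp2 in step 16.

**Step 5**
Reactants: 7 methyl acetal (C10 vinyl)
Product: 8 C11 aldehyde (2-methoxy-THF-3-carbaldehyde; C9 CH2OTBS trans to C10 CHO)
Conditions: O3, CH2Cl2, −78 °C; then PPh3, −78 °C → rt
Reagents that add atoms: ozone, O=[O+][O-]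
Why: Ozonolysis with reductive work-up cleaves the only alkene to the C11 aldehyde; C10 keeps the favoured trans arrangement and the aldehyde is used at once to avoid epimerisation.

**Step 6**
Reactants: 8 C11 aldehyde
Product: 9 homoallylic alcohol (11R,12R; C11 OH anti to C12 Me; terminal C13=C14 vinyl)
Conditions: (S,S)-diisopropyl tartrate (E)-crotylboronate, 4 Å MS, toluene, −78 °C; then 1 M NaOH
Reagents that add atoms: diisopropyl (4S,5S)-2-[(E)-but-2-en-1-yl]-1,3,2-dioxaborolane-4,5-dicarboxylate, C/C=C/CB1O[C@H](C(=O)OC(C)C)[C@@H](C(=O)OC(C)C)O1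
Why: Crotylboration through a closed chair transition state: the (E)-crotyl unit gives the anti (C11 OH/C12 Me) relation and the tartrate enantiomer is chosen to attack the Felkin face of the C10-branched aldehyde (matched pair), which should set C11 and C12 as in the target.

**Step 7**
Reactants: 9 homoallylic alcohol
Product: 10 bis-silyl ether (C8 OTBS; C11 OTBS)
Conditions: TBSOTf, 2,6-lutidine, CH2Cl2, −78 °C
Reagents that add atoms: tert-butyldimethylsilyl triflate, CC(C)(C)[Si](C)(C)OS(=O)(=O)C(F)(F)F
Why: Silylation of the hindered secondary alcohol with the silyl triflate at low temperature, where the methyl acetal is not ionised; no stereocentre is touched.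

**Step 8**
Reactants: 10 bis-silyl ether
Product: 11 primary alcohol (C8 OH; C11 OTBS)
Conditions: HF·pyridine, pyridine, THF, 0 °C
Reagents that add atoms: none
Why: Selective fluoride-mediated cleavage of the primary silyl ether in the presence of the hindered secondary one (steric differentiation) frees O8 for the ester tether.

**Step 9**
Reactants: 12 ethyl (S)-lactate; 13 2,3-dibromopropene
Product: 14 ethyl (S)-2-[(2-bromoprop-2-en-1-yl)oxy]propanoate
Conditions: NaH, THF/DMF, 0 °C → rt
Reagents that add atoms: none
Why: Williamson ether synthesis at the allylic bromide (SN2), the vinylic bromide being inert; any erosion of the lactate centre is irrelevant because C3 becomes sp2 in step 17.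

**Step 10**
Reactants: 14 ethyl (S)-2-[(2-bromoprop-2-en-1-yl)oxy]propanoate
Product: 15 (S)-2-[(2-bromoprop-2-en-1-yl)oxy]propanoic acid
Conditions: LiOH, THF/H2O, 0 °C; then 1 M HCl
Reagents that add atoms: lithium hydroxide, [Li+].[OH-]
Why: Ester saponification; the vinyl bromide and the allyl ether are stable to aqueous hydroxide.

**Step 11**
Reactants: 11 primary alcohol (C8 OH; C11 OTBS); 15 (S)-2-[(2-bromoprop-2-en-1-yl)oxy]propanoic acid
Product: 16 ester (O8 acylated by 15; terminal vinyl; vinyl bromide)
Conditions: EDC·HCl, DMAP, CH2Cl2, 0 °C → rt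
Reagents that add atoms: none
Why: Carbodiimide esterification (Steglich conditions) of the primary alcohol attaches the lactate unit that will become the temporary lactone; no stereocentre is set.

**Step 12**
Reactants: 16 ester
Product: 17 C14 primary alcohol
Conditions: 9-BBN, THF, 0 °C → rt; then H2O2, aq. NaOAc, 0 °C
Reagents that add atoms: hydrogen peroxide, OO
Why: Anti-Markovnikov hydroboration–oxidation: 9-BBN should react only with the monosubstituted C13=C14 alkene and leave the electron-poor 2-bromoalkene and the ester alone, and the buffered peroxide oxidation spares the ester.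

**Step 13**
Reactants: 17 C14 primary alcohol
Product: 18 C14 aldehyde
Conditions: Dess–Martin periodinane, NaHCO3, CH2Cl2, 0 °C → rt
Reagents that add atoms: none
Why: Dess–Martin oxidation of the primary alcohol to the aldehyde under buffered, non-acidic conditions that keep the acetal and silyl ether intact.

**Step 14**
Reactants: 18 C14 aldehyde
Product: 19 13-membered macrolactone (C14 OH both epimers; C15=CH2; C2 methyl acetal)
Conditions: CrCl2, NiCl2 (cat.), DMSO/THF, rt, high dilution (slow addition)
Reagents that add atoms: none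
Why: Nozaki–Hiyama–Kishi macrocyclisation (nickel-catalysed activation of the vinyl bromide, addition of the alkenylchromium to the aldehyde) should close the 13-membered ring; both C14 epimers are usable because C14 becomes a cation in step 17.

**Step 15**
Reactants: 19 macrolactone allylic alcohol
Product: 20 macrolactone C14 pivalate
Conditions: PivCl, pyridine, DMAP (cat.), CH2Cl2, 0 °C → rt
Reagents that add atoms: pivaloyl chloride, CC(C)(C)C(=O)Cl
Why: DMAP-catalysed acylation gives an allylic ester without α-hydrogens, which survives the amide base of step 17 and later serves as the leaving group.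

**Step 16**
Reactants: 20 macrolactone C14 pivalate
Product: 21 macrolactone 2,3-dihydrofuran (C1=C2 enol ether; C14 OPiv; C11 OTBS)
Conditions: TMSOTf, i-Pr2NEt, CH2Cl2, −20 → 0 °C
Reagents that add atoms: none
Why: Acetal-to-enol-ether elimination: the silyl triflate ionises the methyl acetal to the C2 oxocarbenium ion and the amine removes a C1 proton, which should give the 2,3-dihydrofuran while the allylic pivalate, lactone and silyl ether stay untouched under the buffered conditions.

**Step 17**
Reactants: 21 macrolactone 2,3-dihydrofuran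
Product: 25 cage lactone (THF; cyclohexane; oxepane; C3–C4(=O)–O–C8 lactone bridge; C15=CH2; C11 OTBS), via silyl ketene acetal 22 (not isolated), via allyl cation 23 (not isolated), via oxocarbenium ion 24 (not isolated)
Conditions: LDA, TBSCl, THF/DMPU, −78 °C; pentane, filtration, evaporation; then TMSOTf (cat.), 2,6-di-tert-butyl-4-methylpyridine, CH2Cl2, −78 → −30 °C, high dilution
Reagents that add atoms: none
Why: Proposed new method: after O-silylation of the lactone enolate (22), silyl triflate ionises the allylic pivalate to the 2-substituted allyl cation 23, the dihydrofuran attacks its C14 terminus through C1 (6-exo closure of the cyclohexane), and the C2 oxocarbenium ion 24 so formed is attacked by C3 of the silyl ketene acetal (7-membered closure that creates the oxepane and, through the C3–C4(=O)–O–C8 strand, the bridging seven-membered lactone), the silyl group leaving with pivalate so that the Lewis acid turns over. The closest known reactions are allyl-cation-initiated cation–olefin cyclisations, the Mukaiyama aldol–Prins cascade in which an enol ether acts first as nucleophile and then as oxocarbenium electrophile, and Mukaiyama-type additions of silyl ketene acetals to cyclic oxocarbenium ions; what is new is their union as a transannular (5+2) annulation across an enol ether. C1 is set by the three-atom tether from C10, which allows only a cis ring fusion, and C14 by a chair-like closure in which C15 stays equatorial, away from the axial C12 methyl, which puts H14 anti to H1. C2 is set by the lactone strand, which is anchored to C9 and can reach only the face of the oxocarbenium ion syn to C8; this also forces the oxepane to be trans-fused to the THF, a fusion an untethered C3 nucleophile would not choose, and obliges the cyclohexane to relax to a twist-boat, the only conformation compatible with the trans,trans-fused oxepane of the target. C3 is set by the two rings that close on it: C4 must point under the THF towards C9 and the ether oxygen towards C14, which leaves the methyl group outside and allows one configuration only. The step needs chemoselectivity for C1 over C3 in the capture of the allyl cation, secured because C3 is tied to the central allyl carbon (a 5-endo closure on either terminus) whereas C1 closes 6-exo, and it needs the oxocarbenium ion to wait for C3, secured by the non-nucleophilic counter-ion and the hindered base.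

**Step 18**
Reactants: 25 cage lactone
Product: 26 lactol (C4 hemiacetal; both anomers)
Conditions: DIBAL-H, CH2Cl2, −78 °C
Reagents that add atoms: none
Why: Partial reduction of the hindered lactone with DIBAL-H at low temperature should stop at the lactol (stable aluminium hemiacetal), which differentiates C4 (aldehyde level) from C8 (alcohol).

**Step 19**
Reactants: 26 lactol
Product: 27 alkenyl dioxolane (C4=C5 E/Z; C8 OH free; C15=CH2)
Conditions: [(1,3-dioxolan-2-yl)methyl]triphenylphosphonium bromide, KOt-Bu, THF, 0 °C → rt
Reagents that add atoms: [(1,3-dioxolan-2-yl)methyl]triphenylphosphonium bromide, [Br-].C1COC(C[P+](c2ccccc2)(c2ccccc2)c2ccccc2)O1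
Why: Wittig olefination of the open hydroxy-aldehyde form of the lactol with a non-stabilised acetal-bearing ylide adds C5 and C6 (C6 masked as a dioxolane) and releases O8; the alkene geometry is irrelevant because the bond is saturated in step 20.

**Step 20**
Reactants: 27 alkenyl dioxolane
Product: 28 saturated dioxolane alcohol (15R methyl; C4–C5 saturated; C8 OH)
Conditions: H2 (1 atm), Pt/C, EtOAc, rt
Reagents that add atoms: none
Why: Heterogeneous catalytic hydrogenation saturates C4=C5 and the exocyclic C15 alkene; hydrogen should be delivered to the oxepane face opposite to the C13 methylene on the neighbouring C14, which sets C15 (H15 syn to H14), and platinum is chosen to limit allylic C–O hydrogenolysis.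

**Step 21**
Reactants: 28 saturated dioxolane alcohol
Product: 29 C8 aldehyde
Conditions: Dess–Martin periodinane, NaHCO3, CH2Cl2, 0 °C → rt
Reagents that add atoms: none
Why: Dess–Martin oxidation to the α-alkoxy aldehyde under buffered conditions that should not epimerise C9.

**Step 22**
Reactants: 29 C8 aldehyde
Product: 30 (Z)-vinyl iodide (C8=C7(I)CH3; iodine cis to C9)
Conditions: (1-iodoethyl)triphenylphosphonium iodide, NaHMDS, THF/DMPU, −78 → −20 °C
Reagents that add atoms: (1-iodoethyl)triphenylphosphonium iodide, CC(I)[P+](c1ccccc1)(c1ccccc1)c1ccccc1.[I-]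
Why: Stork–Zhao olefination with the α-iodo ethylidene ylide should give the trisubstituted (Z)-vinyl iodide (iodine cis to C9) through the kinetically preferred cis-oxaphosphetane.

**Step 23**
Reactants: 30 (Z)-vinyl iodide
Product: 31 C11 alcohol
Conditions: TBAF, THF, rt → 45 °C
Reagents that add atoms: none
Why: Fluoride-mediated cleavage of the secondary silyl ether; the vinyl iodide and the dioxolane are inert.

**Step 24**
Reactants: 31 C11 alcohol
Product: 32 C11 acetate
Conditions: Ac2O, pyridine, DMAP (cat.), CH2Cl2, rt
Reagents that add atoms: acetic anhydride, CC(=O)OC(C)=O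
Why: DMAP-catalysed acetylation installs the C11 acetate of the target before the C6 hydroxyl exists, which avoids any later differentiation of two secondary alcohols.

**Step 25**
Reactants: 32 C11 acetate
Product: 33 seco aldehyde (C6 CHO; C7 iodide; C11 OAc)
Conditions: PPTS, acetone/H2O, 50 °C
Reagents that add atoms: water, O
Why: Acid-catalysed acetal hydrolysis unmasks the C6 aldehyde; the acetate, the vinyl iodide and the tertiary ether tolerate the mild acid.

**Step 26**
Reactants: 33 seco aldehyde
Product: 34 CNP0289966.2 (target)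
Conditions: CrCl2, NiCl2 (cat.), DMSO, rt, high dilution
Reagents that add atoms: none
Why: Intramolecular Nozaki–Hiyama–Kishi reaction closes the nine-membered oxonane with retention of the (Z)-alkene geometry; the C6 carbinol should arise by addition to the aldehyde face turned away from the tricyclic core, expected to give the (6R) alcohol.

**Compound list**
1 | (R)-5-(hydroxymethyl)dihydrofuran-2(3H)-one | OC[C@H]1CCC(=O)O1 | starting material
2 | (R)-5-[(tert-butyldimethylsilyloxy)methyl]dihydrofuran-2(3H)-one | CC(C)(C)[Si](C)(C)OC[C@H]1CCC(=O)O1 | intermediate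
3 | (5R)-5-[(tert-butyldimethylsilyloxy)methyl]-3-(phenylselanyl)dihydrofuran-2(3H)-one, C3 epimers | CC(C)(C)[Si](C)(C)OC[C@H]1CC([Se]c2ccccc2)C(=O)O1 | intermediate (not isolated)
4 | (R)-5-[(tert-butyldimethylsilyloxy)methyl]furan-2(5H)-one | CC(C)(C)[Si](C)(C)OC[C@H]1C=CC(=O)O1 | intermediate
5 | (4S,5R)-5-[(tert-butyldimethylsilyloxy)methyl]-4-vinyldihydrofuran-2(3H)-one | CC(C)(C)[Si](C)(C)OC[C@H]1[C@H](C=C)CC(=O)O1 | intermediate
6 | lactol of 5 (C2 hemiacetal, anomers) | CC(C)(C)[Si](C)(C)OC[C@H]1[C@H](C=C)CC(O)O1 | intermediate (not isolated)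
7 | methyl acetal: 2-methoxy-THF with C9 CH2OTBS trans to C10 vinyl (anomers) | CC(C)(C)[Si](C)(C)OC[C@H]1[C@H](C=C)CC(OC)O1 | intermediate
8 | C11 aldehyde: 2-methoxy-THF, C9 CH2OTBS trans to C10 CHO | CC(C)(C)[Si](C)(C)OC[C@H]1[C@H](C=O)CC(OC)O1 | intermediate
9 | homoallylic alcohol: C10 carries the (1R,2R)-1-hydroxy-2-methylbut-3-enyl chain (C11 OH anti to C12 Me) | CC(C)(C)[Si](C)(C)OC[C@H]1[C@H]([C@H](O)[C@H](C)C=C)CC(OC)O1 | intermediate
10 | bis-silyl ether of 9 (C8 OTBS, C11 OTBS) | CC(C)(C)[Si](C)(C)OC[C@H]1[C@H]([C@H](O[Si](C)(C)C(C)(C)C)[C@H](C)C=C)CC(OC)O1 | intermediate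
11 | primary alcohol (C8 OH, C11 OTBS) | OC[C@H]1[C@H]([C@H](O[Si](C)(C)C(C)(C)C)[C@H](C)C=C)CC(OC)O1 | intermediate
12 | ethyl (S)-lactate | C[C@H](O)C(=O)OCC | starting material
13 | 2,3-dibromopropene | C=C(Br)CBr | starting material
14 | ethyl (S)-2-[(2-bromoprop-2-en-1-yl)oxy]propanoate | C=C(Br)CO[C@@H](C)C(=O)OCC | intermediate
15 | (S)-2-[(2-bromoprop-2-en-1-yl)oxy]propanoic acid | C=C(Br)CO[C@@H](C)C(=O)O | intermediate
16 | ester of 11 (at O8) with acid 15 | C=C(Br)CO[C@@H](C)C(=O)OC[C@H]1[C@H]([C@H](O[Si](C)(C)C(C)(C)C)[C@H](C)C=C)CC(OC)O1 | intermediate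
17 | C14 primary alcohol | C=C(Br)CO[C@@H](C)C(=O)OC[C@H]1[C@H]([C@H](O[Si](C)(C)C(C)(C)C)[C@H](C)CCO)CC(OC)O1 | intermediate
18 | C14 aldehyde | C=C(Br)CO[C@@H](C)C(=O)OC[C@H]1[C@H]([C@H](O[Si](C)(C)C(C)(C)C)[C@H](C)CC=O)CC(OC)O1 | intermediate
19 | 13-membered macrolactone, C14 allylic alcohol (both epimers), C15 exocyclic methylene, C2 methyl acetal | C=C1CO[C@@H](C)C(=O)OC[C@H]2[C@H]([C@H](O[Si](C)(C)C(C)(C)C)[C@H](C)CC1O)CC(OC)O2 | intermediate
20 | C14 pivalate of 19 | C=C1CO[C@@H](C)C(=O)OC[C@H]2[C@H]([C@H](O[Si](C)(C)C(C)(C)C)[C@H](C)CC1OC(=O)C(C)(C)C)CC(OC)O2 | intermediate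
21 | macrolactone 2,3-dihydrofuran (C1=C2 enol ether, C14 OPiv, C11 OTBS) | C=C1CO[C@@H](C)C(=O)OC[C@H]2[C@H]([C@H](O[Si](C)(C)C(C)(C)C)[C@H](C)CC1OC(=O)C(C)(C)C)C=CO2 | intermediate
22 | silyl ketene acetal of 21 (C3=C4(OTBS), E/Z) | C=C1COC(C)=C(O[Si](C)(C)C(C)(C)C)OC[C@H]2[C@H]([C@H](O[Si](C)(C)C(C)(C)C)[C@H](C)CC1OC(=O)C(C)(C)C)C=CO2 | intermediate (not isolated)
23 | allyl cation (C14–C15–C17) as triflate | C=C1COC(C)=C(O[Si](C)(C)C(C)(C)C)OC[C@H]2[C@H]([C@H](O[Si](C)(C)C(C)(C)C)[C@H](C)C[CH+]1)C=CO2.[O-]S(=O)(=O)C(F)(F)F | intermediate (not isolated)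
24 | C2 oxocarbenium ion after C1–C14 closure, as triflate | C=C1COC(C)=C(O[Si](C)(C)C(C)(C)C)OC[C@@H]2[O+]=C[C@H]3[C@H]1C[C@@H](C)[C@@H](O[Si](C)(C)C(C)(C)C)[C@@H]23.[O-]S(=O)(=O)C(F)(F)F | intermediate (not isolated)
25 | cage lactone: THF, cyclohexane, oxepane and C3–C4(=O)–O–C8 lactone bridge; C15 methylene; C11 OTBS; C1, C2, C3, C9, C10, C11, C12, C14 as in 34 | C=C1CO[C@@]2(C)C(=O)OC[C@@H]3O[C@H]2[C@H]4[C@H]1C[C@@H](C)[C@@H](O[Si](C)(C)C(C)(C)C)[C@@H]34 | intermediate
26 | lactol of 25 (C4 hemiacetal, anomers) | C=C1CO[C@@]2(C)C(O)OC[C@@H]3O[C@H]2[C@H]4[C@H]1C[C@@H](C)[C@@H](O[Si](C)(C)C(C)(C)C)[C@@H]34 | intermediate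
27 | tricyclic core with C3 2-(1,3-dioxolan-2-yl)vinyl arm (C4=C5, E/Z), C9 CH2OH, C15 methylene, C11 OTBS | C=C1CO[C@@](C)(C=CC5OCCO5)[C@H]2O[C@@H](CO)[C@@H]3[C@H](O[Si](C)(C)C(C)(C)C)[C@H](C)C[C@@H]1[C@H]23 | intermediate
28 | saturated dioxolane alcohol (15R methyl, C4–C5 saturated, C8 OH) | C[C@H]1CO[C@@](C)(CCC5OCCO5)[C@H]2O[C@@H](CO)[C@@H]3[C@H](O[Si](C)(C)C(C)(C)C)[C@H](C)C[C@@H]1[C@H]23 | intermediate
29 | C8 aldehyde | C[C@H]1CO[C@@](C)(CCC5OCCO5)[C@H]2O[C@@H](C=O)[C@@H]3[C@H](O[Si](C)(C)C(C)(C)C)[C@H](C)C[C@@H]1[C@H]23 | intermediate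
30 | (Z)-vinyl iodide (C9–CH=C(I)CH3, iodine cis to C9) | C[C@H]1CO[C@@](C)(CCC5OCCO5)[C@H]2O[C@@H](/C=C(\I)C)[C@@H]3[C@H](O[Si](C)(C)C(C)(C)C)[C@H](C)C[C@@H]1[C@H]23 | intermediate
31 | C11 alcohol | C[C@H]1CO[C@@](C)(CCC5OCCO5)[C@H]2O[C@@H](/C=C(\I)C)[C@@H]3[C@H](O)[C@H](C)C[C@@H]1[C@H]23 | intermediate
32 | C11 acetate | C[C@H]1CO[C@@](C)(CCC5OCCO5)[C@H]2O[C@@H](/C=C(\I)C)[C@@H]3[C@H](OC(C)=O)[C@H](C)C[C@@H]1[C@H]23 | intermediate
33 | seco aldehyde (C6 CHO, C7 iodide, C11 OAc) | C[C@H]1CO[C@@](C)(CCC=O)[C@H]2O[C@@H](/C=C(\I)C)[C@@H]3[C@H](OC(C)=O)[C@H](C)C[C@@H]1[C@H]23 | intermediate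
34 | CNP0289966.2 | CC(=O)O[C@H]1[C@@H]2[C@@H]3[C@@H](C[C@H]1C)[C@@H](C)CO[C@@]1(C)CC[C@@H](O)/C(C)=C\[C@@H]2O[C@@H]31 | target

**Totals**
Total steps: 26. Longest linear sequence: 24 steps (steps 1–8 and 11–26; steps 9–10 make the side fragment).

**Steps most likely to fail**

Step 17 (proposed new method). The allyl cation may be captured on the wrong face at C14 or by the ketene acetal instead of the enol ether. The α-allyloxy enolate may also undergo a [2,3]-shift before it is silylated, and the oxocarbenium ion may be quenched before C3 arrives. The fallback splits the cascade into two operations of known type. Setting out from 21, ionisation of the allylic pivalate with BF3·OEt2 in CH2Cl2 at −78 °C in the presence of methanol would give the cyclohexane-fused methyl acetal F1; this is an allyl-cation-initiated cyclisation of an enol ether, ended by alcohol capture of the oxocarbenium ion. The lactone is not yet enolised there, so the ester carbon cannot compete for the cation and C14 epimers can be separated. F1 would then be converted into its silyl ketene acetal (LDA, TBSCl) and cyclised with TMSOTf, a Mukaiyama-type addition of a silyl ketene acetal to the oxocarbenium ion regenerated from the acetal, which comes back to the route at 25.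

Step 26. Facial selectivity at C6 in the nine-membered ring closure may be poor. The fallback replaces substrate control by reagent control. Setting out from 33, the ring closure would be run as before and the product containing the 6-epi alcohol F2 oxidised with Dess–Martin periodinane to the enone F3. Corey–Bakshi–Shibata reduction with the (S)-oxazaborolidine and catecholborane, with the alkenyl arm as the large group, would then return to the route at 34.

Step 20. Hydrogen may be delivered to the wrong face of the C15 methylene, or the allylic C–O bonds at C16 and C3 may be hydrogenolysed. The fallback moves the C15 reduction to the rigid cage and changes its mechanism. Setting out from 25, manganese-catalysed hydrogen-atom-transfer hydrogenation (Mn(dpm)3, PhSiH3, t-BuOOH, i-PrOH), which runs through the tertiary C15 radical and does not cleave allylic ethers, would give the 15-methyl cage lactone F4. DIBAL-H reduction would give the lactol F5 and the Wittig reaction of step 19 the alkenyl dioxolane F6. Diimide (potassium azodicarboxylate, AcOH) would then saturate the C4=C5 bond, which comes back to the route at 28.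

**Further compounds**
F1 | step 17 | cyclohexane-fused 2-methoxy-THF macrolactone (C1–C14 bond formed, C2 methyl acetal anomers, lactone not enolised) | C=C1CO[C@@H](C)C(=O)OC[C@@H]2OC(OC)[C@H]3[C@H]1C[C@@H](C)[C@@H](O[Si](C)(C)C(C)(C)C)[C@@H]23
F2 | step 26 | 6-epi-34 (6S alcohol) | CC(=O)O[C@H]1[C@@H]2[C@@H]3[C@@H](C[C@H]1C)[C@@H](C)CO[C@@]1(C)CC[C@H](O)/C(C)=C\[C@@H]2O[C@@H]31
F3 | step 26 | C6 enone of 34 | CC(=O)O[C@H]1[C@@H]2[C@@H]3[C@@H](C[C@H]1C)[C@@H](C)CO[C@@]1(C)CCC(=O)/C(C)=C\[C@@H]2O[C@@H]31
F4 | step 20 | 15-methyl cage lactone (15R) | C[C@H]1CO[C@@]2(C)C(=O)OC[C@@H]3O[C@H]2[C@H]4[C@H]1C[C@@H](C)[C@@H](O[Si](C)(C)C(C)(C)C)[C@@H]34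
F5 | step 20 | lactol of F4 (C4 hemiacetal, anomers) | C[C@H]1CO[C@@]2(C)C(O)OC[C@@H]3O[C@H]2[C@H]4[C@H]1C[C@@H](C)[C@@H](O[Si](C)(C)C(C)(C)C)[C@@H]34
F6 | step 20 | alkenyl dioxolane with 15R methyl (C4=C5 E/Z, C8 OH) | C[C@H]1CO[C@@](C)(C=CC5OCCO5)[C@H]2O[C@@H](CO)[C@@H]3[C@H](O[Si](C)(C)C(C)(C)C)[C@H](C)C[C@@H]1[C@H]23
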